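**Retrosynthetic overview**
1. Target 19 ⇐ double angeloylation of the all-cis epoxy-diol 16. The C8 acetate is carried from step 5, so no protecting groups are used.
2. 16 ⇐ Pd/formate hydrogenolysis of the alkenyl oxirane in bis-epoxy alcohol 15. This goes with inversion at C1, removes the helper C1–C2 oxirane and keeps the C4–C5 oxirane.
3. 15 ⇐ acyclic trienyne carbinol 13 in one flask. Ring-closing enyne metathesis forms the carbocycle first, then an OH-directed double epoxidation forms both oxiranes. C1, C2, C4 and C5 are all relayed from C3.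
4. 13 ⇐ asymmetric Ni/Cr coupling of Z-vinyl iodide 11 with acrolein (sets C3). 11 ⇐ asymmetric alkynylation of 4-methylpent-3-enal with enyne 6 (sets C8).
5. 6 ⇐ but-2-yn-1-ol by trans-hydroalumination/iodination, bromination and ethynyl coupling.

Assumption: locants are ring C1 (side chain), C2, C3, C4 (methyl), C5, C6, then C7(=C14H2), C8 (OAc), C9, C10=C11. The antipode of each chiral ligand is defined by the aldehyde face it must attack, and would be confirmed by Mosher analysis on first use.

**Step 1**
Reactants: 1 but-2-yn-1-ol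
Product: 3 (Z)-3-iodobut-2-en-1-ol, via cyclic alkenylaluminate 2 (not isolated)
Conditions: Red-Al (1.6 equiv), Et2O, 0 °C → rt; then I2, THF, −78 → 0 °C
Reagents that add atoms: iodine, II
Why: Hydroxyl-directed trans-hydroalumination puts Al on the distal alkyne carbon in a five-membered chelate, and iodinolysis with retention gives only the Z vinyl iodide, which fixes the geometry of the later ring alkene C4=C5.

**Step 2**
Reactants: 3 (Z)-3-iodobut-2-en-1-ol
Product: 4 (Z)-1-bromo-3-iodobut-2-ene
Conditions: CBr4, PPh3, CH2Cl2, 0 °C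
Reagents that add atoms: carbon tetrabromide, BrC(Br)(Br)Br
Why: The Appel reaction is a neutral SN2 at the primary allylic carbon, so there is no allylic shift and the Z geometry is kept.

**Step 3**
Reactants: 4 (Z)-1-bromo-3-iodobut-2-ene; 5 ethynylmagnesium bromide
Product: 6 (Z)-5-iodohex-4-en-1-yne
Conditions: 5 (2.5 equiv), CuBr·SMe2 (10 mol %), THF, 0 °C → rt
Reagents that add atoms: none
Why: Copper-catalysed SN2 coupling of an alkynyl Grignard with a primary allylic bromide gives the skipped enyne, and the sp-carbanion does not exchange with the vinyl iodide.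

**Step 4**
Reactants: 7 4-methylpent-3-en-1-ol
Product: 8 4-methylpent-3-enal
Conditions: Dess–Martin periodinane, CH2Cl2, 0 °C; short plug, used at once
Reagents that add atoms: none
Why: Dess–Martin oxidation stops at the aldehyde under conditions mild enough that the β,γ-alkene does not move into conjugation.

**Step 5**
Reactants: 6 (Z)-5-iodohex-4-en-1-yne; 8 4-methylpent-3-enal
Product: 11 (2Z,7S)-2-iodo-10-methylundeca-2,9-dien-5-yn-7-yl acetate, via alkynyl(methyl)zinc 9 (not isolated), via methylzinc alkoxide 10 (not isolated)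
Conditions: 6, Me2Zn, ProPhenol (20 mol %, antipode for Re-face attack), Ph3P=O (40 mol %), toluene, 0 °C; slow addition of 8; then Ac2O, rt
Reagents that add atoms: acetic anhydride, CC(=O)OC(C)=O
Why: In this dinuclear-zinc catalytic asymmetric alkynylation the catalyst binds aldehyde and alkynylzinc together and delivers the alkynyl group to the Re face (C8 = S), and the zinc alkoxide is acetylated in the same flask.

**Step 6**
Reactants: 11 (2Z,7S)-2-iodo-10-methylundeca-2,9-dien-5-yn-7-yl acetate; 12 acrolein
Product: 13 (3R,4Z,9S)-3-hydroxy-4,12-dimethyltrideca-1,4,11-trien-7-yn-9-yl acetate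
Conditions: 12 (3 equiv), CrCl2 (3 equiv), chiral oxazoline–sulfonamide ligand (3.3 equiv, antipode for Si-face attack), Et3N (3.3 equiv), NiCl2 (2 mol %), THF, rt
Reagents that add atoms: none
Why: In this asymmetric Nozaki–Hiyama–Kishi alkenylation Ni inserts only into C–I with retention of the Z geometry, the alkenyl-Cr(III) adds 1,2 to acrolein without touching acetate or alkyne, and the ligand on Cr directs Si-face attack to set C3 = R.

**Step 7 (key step)**
Reactants: 13 (3R,4Z,9S)-3-hydroxy-4,12-dimethyltrideca-1,4,11-trien-7-yn-9-yl acetate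
Product: 15 (1S,2S,3R,4R,5S,8S)-8-acetoxy-1,2:4,5-diepoxybisabola-7(14),10-dien-3-ol (both oxiranes syn to the OH), via cyclohexadienol 14 (not isolated)
Conditions: Grubbs II (5 mol %), C2H4 (1 atm), CH2Cl2 (5 mM), 25–35 °C; Ar purge, DMSO (0.5 equiv), 2,6-lutidine (0.3 equiv), 0 °C; VO(acac)2 (10 mol %), t-BuOOH (2.4 equiv, decane), 0 °C
Reagents that add atoms: tert-butyl hydroperoxide, CC(C)(C)OO
Why: Proposed new method: ring-closing enyne metathesis of the 1,7-enyne (closest known types: enyne ring closure under ethylene and RCM of 1,4,7-trien-3-ols to cyclohexadienols) closes the carbocycle and moves the vinyl CH2 onto C7, and the acid-labile bis-allylic alcohol 14 is used at once for a vanadium-catalysed hydroxyl-directed epoxidation in which the V(V) alkoxide–peroxide delivers oxygen to both flanking ring alkenes on the OH face only, so C1, C2, C4 and C5 are all set syn to C3 while C7=C14 and C10=C11, which are not allylic to a free hydroxyl, are left alone.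

**Step 8**
Reactants: 15 (1S,2S,3R,4R,5S,8S)-8-acetoxy-1,2:4,5-diepoxybisabola-7(14),10-dien-3-ol
Product: 16 (1S,2R,3R,4R,5S,8S)-8-acetoxy-4,5-epoxybisabola-7(14),10-diene-2,3-diol (side chain, both OH and oxirane all cis)
Conditions: Pd2(dba)3·CHCl3 (2.5 mol %), n-Bu3P (5 mol %), HCO2H (1.2 equiv), Et3N (0.5 equiv), THF, 0 °C
Reagents that add atoms: none
Why: In this Pd-catalysed formate hydrogenolysis of an alkenyl oxirane Pd(0) ionises only the strained allylic C1–O bond anti to oxygen, formate loses CO2 to give Pd–H, and hydride passes from the metal face to the more substituted allyl terminus C1, which gives net inversion (H anti, side chain syn to the C2 OH), restores C7=C14 and spares the non-allylic C4–C5 oxirane.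

**Step 9**
Reactants: 16 (1S,2R,3R,4R,5S,8S)-8-acetoxy-4,5-epoxybisabola-7(14),10-diene-2,3-diol; 17 angelic acid
Product: 19 CNP0188566.2 = (1S,2R,3R,4S,5S,8S)-8-acetoxy-2,3-bis(angeloyloxy)-4,5-epoxybisabola-7(14),10-diene, via mixed anhydride 18 (not isolated)
Conditions: 17 (6 equiv), 2,4,6-trichlorobenzoyl chloride (6 equiv), Et3N (6 equiv), toluene, rt, filter; then 16, toluene, 80 °C, no DMAP
Reagents that add atoms: none
Why: Yamaguchi-type mixed-anhydride acylation without a nucleophilic catalyst esterifies both hindered hydroxyls while avoiding the addition–elimination path that turns angelate into tiglate, and no stereocentre is touched (the C4 descriptor changes from R to S only through CIP priorities).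

**Compound list**
1 | but-2-yn-1-ol | CC#CCO | starting material
2 | sodium cyclic (Z)-alkenylaluminate (O–Al–C chelate, two 2-methoxyethoxy ligands) | CC1=CCO[Al-]1(OCCOC)OCCOC.[Na+] | intermediate
3 | (Z)-3-iodobut-2-en-1-ol | C/C(I)=C/CO | intermediate
4 | (Z)-1-bromo-3-iodobut-2-ene | C/C(I)=C/CBr | intermediate
5 | ethynylmagnesium bromide | C#C[Mg]Br | starting material
6 | (Z)-5-iodohex-4-en-1-yne | C/C(I)=C/CC#C | intermediate
7 | 4-methylpent-3-en-1-ol | CC(C)=CCCO | starting material
8 | 4-methylpent-3-enal | CC(C)=CCC=O | intermediate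
9 | methyl[(Z)-5-iodohex-4-en-1-yn-1-yl]zinc | C[Zn]C#CC/C=C(/C)I | intermediate
10 | methylzinc (2Z,7S)-2-iodo-10-methylundeca-2,9-dien-5-yn-7-olate | C[Zn]O[C@@H](CC=C(C)C)C#CC/C=C(/C)I | intermediate
11 | (2Z,7S)-2-iodo-10-methylundeca-2,9-dien-5-yn-7-yl acetate | CC(=O)O[C@@H](CC=C(C)C)C#CC/C=C(/C)I | intermediate
12 | acrolein | C=CC=O | starting material
13 | (3R,4Z,9S)-3-hydroxy-4,12-dimethyltrideca-1,4,11-trien-7-yn-9-yl acetate | C=C[C@@H](O)/C(C)=C\CC#C[C@H](CC=C(C)C)OC(C)=O | intermediate
14 | (3S)-2-[(3R)-3-hydroxy-4-methylcyclohexa-1,4-dien-1-yl]-6-methylhepta-1,5-dien-3-yl acetate | C=C([C@H](CC=C(C)C)OC(C)=O)C1=C[C@@H](O)C(C)=CC1 | intermediate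
15 | (1S,2S,3R,4R,5S,8S)-8-acetoxy-1,2:4,5-diepoxybisabola-7(14),10-dien-3-ol, both oxiranes syn to OH | C=C([C@H](CC=C(C)C)OC(C)=O)[C@@]13C[C@@H]2O[C@]2(C)[C@H](O)[C@@H]1O3 | intermediate
16 | (1S,2R,3R,4R,5S,8S)-8-acetoxy-4,5-epoxybisabola-7(14),10-diene-2,3-diol, all-cis | C=C([C@H](CC=C(C)C)OC(C)=O)[C@@H]1C[C@@H]2O[C@]2(C)[C@H](O)[C@@H]1O | intermediate
17 | angelic acid, (Z)-2-methylbut-2-enoic acid | C/C=C(/C)C(=O)O | starting material
18 | angelic 2,4,6-trichlorobenzoic anhydride | C/C=C(/C)C(=O)OC(=O)c1c(Cl)cc(Cl)cc1Cl | intermediate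
19 | CNP0188566.2 | C=C([C@H](CC=C(C)C)OC(C)=O)[C@@H]1C[C@@H]2O[C@]2(C)[C@H](OC(=O)/C(C)=C\C)[C@@H]1OC(=O)/C(C)=C\C | target

**Totals:** 9 steps. The longest linear sequence is 8 steps (1, 2, 3, 5, 6, 7, 8, 9).

**Steps most likely to fail**

Step 7. Alcohol 14 is an arene hydrate and may lose water to give the styrene-type arene, or be oxidised by Ru/V residues, before both epoxidations finish. Fallback: uncouple ring closure from oxidation. Starting from 13, silylate (TESCl, imidazole) to the triethylsilyl ether of the trienyne carbinol F3. Close the ring with Grubbs II under ethylene to the silyl-masked cyclohexadienol F4, which can be purified on Et3N-deactivated silica free of ruthenium. Unmask with AcOH-buffered TBAF at 0 °C to 14 and epoxidise it immediately with VO(acac)2/t-BuOOH. The route is rejoined at 15.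

Step 8. The C8 acetate is itself allylic to C7=C14, so Pd(0) may also reduce or transpose it. Fallback without Pd(0): starting from 15, a Lewis-acid Meinwald rearrangement (cat. BF3·OEt2, CH2Cl2, −78 °C) ionises the tertiary allylic C1–O bond. H-2 then shifts to C1 anti to the leaving oxygen and gives the C1-correct α-hydroxy-β,γ-unsaturated ketone F5. L-Selectride at −78 °C attacks its carbonyl from the face opposite the side chain, OH-3 and oxirane, giving the axial cis alcohol. The route is rejoined at 16.

Step 6. Acrolein is a very small aldehyde, so facial control by the chromium ligand may be modest. Fallback: set C3 by reduction instead of addition. Starting from 11, run the Ni/Cr coupling without ligand (CrCl2, cat. NiCl2, DMSO) to the C3-epimeric carbinol mixture F1. Oxidise with MnO2 to the cross-conjugated divinyl ketone F2. Reduce with (S)-Me-CBS/catecholborane at −78 °C, where the α-methylalkenyl arm acts as the large group. The route is rejoined at 13.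

**Further compounds**
F1 | step 6 | (4Z,9S)-3-hydroxy-4,12-dimethyltrideca-1,4,11-trien-7-yn-9-yl acetate, C3 epimers | C=CC(O)/C(C)=C\CC#C[C@H](CC=C(C)C)OC(C)=O
F2 | step 6 | (4Z,9S)-4,12-dimethyl-3-oxotrideca-1,4,11-trien-7-yn-9-yl acetate | C=CC(=O)/C(C)=C\CC#C[C@H](CC=C(C)C)OC(C)=O
F3 | step 7 | (3R,4Z,9S)-4,12-dimethyl-3-(triethylsilyloxy)trideca-1,4,11-trien-7-yn-9-yl acetate | C=C[C@@H](O[Si](CC)(CC)CC)/C(C)=C\CC#C[C@H](CC=C(C)C)OC(C)=O
F4 | step 7 | (3S)-6-methyl-2-[(3R)-4-methyl-3-(triethylsilyloxy)cyclohexa-1,4-dien-1-yl]hepta-1,5-dien-3-yl acetate | C=C([C@H](CC=C(C)C)OC(C)=O)C1=C[C@@H](O[Si](CC)(CC)CC)C(C)=CC1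
F5 | step 8 | (1S,3S,4R,5S,8S)-8-acetoxy-4,5-epoxy-3-hydroxybisabola-7(14),10-dien-2-one | C=C([C@H](CC=C(C)C)OC(C)=O)[C@@H]1C[C@@H]2O[C@]2(C)[C@H](O)C1=O
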